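## Assumptions
- The acyl chain in the target SMILES has 32 carbons (CH3(CH2)30C(=O)–). The target is therefore 4-hydroxyphenethyl dotriacontanoate (tyrosol lacceroate).
- The target is achiral, with no stereocenters. The only ring is the benzene ring, so no ring-forming or stereochemical steps are needed.
- Compounds 7 and 8 are commercial catalyst components. They are numbered and classed as starting materials because they are purchased, not made in the route.

## Retrosynthetic overview
1. Disconnect the ester C(sp3)–O bond as an anti-Markovnikov hydroacyloxylation. This gives dotriacontanoic acid plus unprotected 4-vinylphenol, so the tyrosol unit and the ester form in one step with no phenol protection (proposed new step).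
2. Disconnect the C32 acid at its central C16–C16 bond by Cu-catalysed Grignard/alkyl bromide coupling. This gives C16H33MgBr plus 16-bromohexadecanoic acid.
3. 4-Vinylphenol comes from commercial 4-acetoxystyrene by methanolysis.
4. The order of bond formation is C–C (chain), then C–O (ester).

## Forward route

**Step 1**
Reactants: 1 (1-bromohexadecane)
Product: 2 (hexadecylmagnesium bromide)
Conditions: Mg turnings, I2 (cat.), THF, 40 °C, 2 h
Reagents that add atoms: magnesium, [Mg]
Why: Standard Grignard formation from a primary alkyl bromide, in which Mg inserts into the C–Br bond.

**Step 2**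
Reactants: 3 (16-bromohexadecanoic acid), 2 (hexadecylmagnesium bromide)
Product: 4 (dotriacontanoic acid)
Conditions: (i) 3, MeMgCl (1.0 equiv), THF, 0 °C, to form the Mg carboxylate; (ii) 2 (1.6 equiv), Li2CuCl4 (5 mol%), THF/NMP 10:1, −10 → 25 °C, 12 h; (iii) 1 M HCl
Reagents that add atoms: none. MeMgCl is lost as CH4, Li2CuCl4 is catalytic, and HCl only protonates the carboxylate.
Why: Kochi/Fouquet–Schlosser Cu-catalysed sp3–sp3 coupling of a primary alkyl Grignard with a primary alkyl bromide. The carboxylic acid is masked in situ as its magnesium salt, so it survives the Grignard. The C16–C16 bond forms here, giving 16 + 16 = 32 carbons. The by-products dotriacontane and hexadecane are non-polar and are removed by silica chromatography (hexane, then EtOAc/hexane/AcOH) or recrystallisation.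

**Step 3**
Reactants: 5 (4-acetoxystyrene)
Product: 6 (4-vinylphenol)
Conditions: K2CO3, MeOH, 0 °C, 30 min; quench with cold sat. aq. NH4Cl, extract; use immediately as a DCE solution
Reagents that add atoms: none. The acetyl group leaves as methyl acetate.
Why: Mild methanolysis (transesterification) of a phenyl acetate. The vinyl group is untouched.

**Step 4 (key step)**
Reactants: 4 (dotriacontanoic acid, 1.0 equiv), 6 (4-vinylphenol, 1.5 equiv)
Product: 9 (4-hydroxyphenethyl dotriacontanoate, the target)
Conditions: 7 (9-mesityl-10-methylacridinium BF4, 2 mol%), 8 (PhSSPh, 10 mol%), DCE/PhCF3 1:1 (0.05 M), 450 nm blue LEDs, 45 °C, 18 h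
Reagents that add atoms: none. Catalysts 7 and 8 are not incorporated into the product.
Why: Proposed new method: the closest known reaction is the acridinium/thiol co-catalysed anti-Markovnikov addition of carboxylic acids to styrenes and alkenes, extended here to an unprotected p-hydroxystyrene and a C32 fatty acid so the phenol is never protected. Excited Mes-Acr+ oxidises 4-vinylphenol to its radical cation. The carboxylic acid adds at the terminal CH2, giving the para-OH-stabilised benzylic radical, which takes H• from PhSH (formed in situ from PhSSPh). The resulting PhS• is reduced by Acr• to PhS⁻ and protonated, closing the cycle. Any phenoxyl-type radical from O–H oxidation is reduced back to the phenol by Acr• (unproductive but not destructive), and excess vinylphenol offsets oligomerisation. The product has no stereocenter, so none needs to be set.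

## Compound list
1 | 1-bromohexadecane | CCCCCCCCCCCCCCCCBr | starting material
2 | hexadecylmagnesium bromide | CCCCCCCCCCCCCCCC[Mg]Br | intermediate
3 | 16-bromohexadecanoic acid | OC(=O)CCCCCCCCCCCCCCCBr | starting material
4 | dotriacontanoic (lacceroic) acid | CCCCCCCCCCCCCCCCCCCCCCCCCCCCCCCC(=O)O | intermediate
5 | 4-acetoxystyrene | CC(=O)Oc1ccc(C=C)cc1 | starting material
6 | 4-vinylphenol | C=Cc1ccc(O)cc1 | intermediate
7 | 9-mesityl-10-methylacridinium tetrafluoroborate (photocatalyst) | Cc1cc(C)c(c(C)c1)-c1c2ccccc2[n+](C)c2ccccc12.F[B-](F)(F)F | starting material
8 | diphenyl disulfide (HAT co-catalyst precursor) | c1ccccc1SSc1ccccc1 | starting material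
9 | 4-hydroxyphenethyl dotriacontanoate | CCCCCCCCCCCCCCCCCCCCCCCCCCCCCCCC(=O)OCCc1ccc(O)cc1 | target

## Totals
- Total steps: 4.
- Longest linear sequence: 3 steps (1 → 2 → 4 → 9, i.e. Steps 1, 2 and 4). Step 3 is a convergent side branch.

## Three steps most likely to fail
1. **Step 4 (proposed new step).** The phenol may be oxidised or oligomerised, or the C32 acid may have poor solubility. Fallback using known chemistry:
   - Convert 4 to its acid chloride (oxalyl chloride, cat. DMF, toluene, 50 °C).
   - Esterify with commercial 2-(4-benzyloxyphenyl)ethanol (pyridine, DMAP, 60 °C).
   - Remove the benzyl group by H2, Pd/C in warm THF to give 9.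
2. **Step 2.** The long-chain magnesium carboxylate may gel or be insoluble, and homocoupling may compete. Fallback with a different approach:
   - Wittig-couple the hexadecyltriphenylphosphonium ylide with methyl 16-oxohexadecanoate.
   - Hydrogenate the alkene (H2, Pd/C).
   - Saponify the ester (KOH, THF/EtOH/H2O) to give 4.
3. **Step 3 (and supply of 6).** 4-Vinylphenol polymerises easily. Fallback:
   - Run Step 4 directly on 4-acetoxystyrene (5).
   - Selectively cleave the aryl acetate in the product with hydrazinium acetate in DMF at rt, which leaves the primary alkyl ester intact.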